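**Retrosynthetic overview**
1. Last bonds: the C8 ester (alcohol 15 + acid 20), C12 by hydroxycarbonylation of a C11 enol triflate, and C15–OH with C4=C5 by 1,3-transposition of a C5 allylic silyl ether.
2. C14 comes from methylenation of a C10 ketone; H1 comes from SmI2 cleavage of the C1–O bridge of a 7-oxanorbornanone.
3. Key step: intramolecular Diels–Alder reaction of a 3-methoxyfuran with a tethered (Z)-enone (8 → 9). Ring A (tether) and ring B (cycloadduct) form together; C1, C6, C7 and C8 are set from the temporary C5 stereocentre.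
4. Triene 8 comes from 3-methoxyfuran, 2-bromo-4-iodobut-1-ene and (2Z)-4-oxopent-2-enal (oxidative ring opening of 2-methylfuran), joined by alkylation and an asymmetric Nozaki–Hiyama–Kishi coupling (CrCl2/NiCl2).
5. Acid 20 comes from (R)-glyceraldehyde acetonide (alkyne, then Markovnikov hydroalumination/CO2).

Locants follow cadinane numbering (ring A = C1–C6; ring B = C1, C6–C10; C11–C13 on C7; C14 on C10; C15 on C4; primes = acyl chain). α is the face of ring B that carries O8.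
Assumption: 1, 3, 6 and 16 are bought, and the antipode of Kishi's oxazoline–sulfonamide ligand that gives the 5S carbinol in step 4 is used (checked once by Mosher analysis).

**Step 1**
Reactants: 1 3-bromobut-3-en-1-ol
Product: 2 2-bromo-4-iodobut-1-ene
Conditions: I2, PPh3, imidazole, CH2Cl2, 0 °C to rt
Reagents that add atoms: iodine, II
Why: Appel-type (Garegg–Samuelsson) iodination of the primary alcohol, with the vinyl bromide inert and no stereocentre involved.

**Step 2**
Reactants: 3 3-methoxyfuran; 2 2-bromo-4-iodobut-1-ene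
Product: 5 2-(3-bromobut-3-en-1-yl)-3-methoxyfuran, via lithiofuran 4 (not isolated)
Conditions: n-BuLi, THF, −78 to 0 °C; then 2, DMPU, −78 °C to rt
Reagents that add atoms: none
Why: directed α-lithiation at C2 (between the ring oxygen and the OMe carbon) followed by SN2 alkylation with the primary iodide, the sp2 C–Br bond being untouched.

**Step 3**
Reactants: 6 2-methylfuran
Product: 7 (2Z)-4-oxopent-2-enal
Conditions: dimethyldioxirane, acetone, −78 to 0 °C; used at once
Reagents that add atoms: dimethyldioxirane, CC1(C)OO1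
Why: oxidative ring opening of the furan (epoxidation, then electrocyclic opening) gives the enedicarbonyl with Z geometry because the alkene is the former ring C3=C4 bond.

**Step 4**
Reactants: 5 2-(3-bromobut-3-en-1-yl)-3-methoxyfuran; 7 (2Z)-4-oxopent-2-enal
Product: 8 (3Z,5S)-8-(3-methoxyfuran-2-yl)-6-methylidene-5-(triethylsilyloxy)oct-3-en-2-one
Conditions: CrCl2 (10 mol %), Kishi oxazoline–sulfonamide ligand (11 mol %), NiCl2·(2,9-dimethyl-1,10-phenanthroline) (2 mol %), Mn, LiCl, Et3SiCl, proton sponge, MeCN, rt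
Reagents that add atoms: chlorotriethylsilane, CC[Si](Cl)(CC)CC
Why: catalytic asymmetric Nozaki–Hiyama–Kishi coupling in which the alkenylchromium adds 1,2 to the aldehyde only, the chiral ligand sets C5 (S), and Et3SiCl turns the chromium over and caps the alkoxide before it can close onto the Z ketone.

**Step 5**
Reactants: 8 (3Z,5S)-8-(3-methoxyfuran-2-yl)-6-methylidene-5-(triethylsilyloxy)oct-3-en-2-one
Product: 9 7α-acetyl-1α,8α-epoxy-10-methoxy-4-methylidene-(5S)-5-(triethylsilyloxy)-Δ9-octalin (H6β H7β)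
Conditions: toluene (5 mM), BHT, base-washed glass, 60 °C
Reagents that add atoms: none
Why: intramolecular Diels–Alder reaction of the furan (IMDAF) with matched polarity (nucleophilic furan C2 to enone β-carbon C6), in which the four-atom tether enforces the exo mode, the Z alkene puts C5 and the acetyl group cis and both syn to the oxygen bridge, and A(1,3) strain (H5 eclipsing the alkene, OSiEt3 anti to the diene) selects the face, so C1, C6, C7 and C8 follow from C5.

**Step 6**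
Reactants: 9 7α-acetyl-1α,8α-epoxy-10-methoxy-4-methylidene-(5S)-5-(triethylsilyloxy)-Δ9-octalin
Product: 12 1α,8α-epoxy-4-methylidene-(5S)-5-(triethylsilyloxy)-7α-[1-(trifluoromethylsulfonyloxy)ethenyl]decalin-10-one, via potassium enolate 10 (not isolated), via enol triflate 11 (not isolated)
Conditions: KN(SiMe3)2, THF, −78 °C; Comins' reagent, −78 °C; then aq. oxalic acid, THF, 0 °C
Reagents that add atoms: Comins' reagent (N-(5-chloropyridin-2-yl)bis(trifluoromethanesulfonimide)), FC(F)(F)S(=O)(=O)N(c1ccc(Cl)cn1)S(=O)(=O)C(F)(F)F; water, O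
Why: kinetic deprotonation of the methyl ketone at CH3 and O-sulfonylation give the terminal enol triflate, and hydrolysis of the strained methyl enol ether on acidic work-up gives the C10 ketone, which also removes the diene needed for cycloreversion; no stereocentre is touched.

**Step 7**
Reactants: 12 1α,8α-epoxy-4-methylidene-(5S)-5-(triethylsilyloxy)-7α-[1-(trifluoromethylsulfonyloxy)ethenyl]decalin-10-one
Product: 14 8α-hydroxy-4-methylidene-(5S)-5-(triethylsilyloxy)-7α-[1-(trifluoromethylsulfonyloxy)ethenyl]-trans-decalin-10-one (H1α H6β), via samarium enolate 13 (not isolated)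
Conditions: SmI2 (2.5 equiv), THF–MeOH, −78 °C; then DBU (0.2 equiv), CH2Cl2, 0 °C
Reagents that add atoms: none
Why: SmI2 reductive cleavage of the α-alkoxy ketone breaks C1–O and leaves the oxygen on C8 with its configuration, and base equilibration gives the trans-fused decalone because the cis isomer would place C2 syn-axial to the axial C7 group.

**Step 8**
Reactants: 14 8α-hydroxy-4-methylidene-(5S)-5-(triethylsilyloxy)-7α-[1-(trifluoromethylsulfonyloxy)ethenyl]-trans-decalin-10-one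
Product: 15 4,10-dimethylidene-(5S)-5-(triethylsilyloxy)-7α-[1-(trifluoromethylsulfonyloxy)ethenyl]-trans-decalin-8α-ol
Conditions: Cp2TiMe2 (3 equiv), toluene–THF, 65 °C, dark
Reagents that add atoms: dimethyltitanocene (Cp2TiMe2), C[Ti](C)(C1C=CC=C1)C1C=CC=C1
Why: Petasis methylenation through Cp2Ti=CH2 is non-basic, so the C1 stereocentre, the β-hydroxy ketone and the enol triflate survive.

**Step 9**
Reactants: 16 (4R)-2,2-dimethyl-1,3-dioxolane-4-carbaldehyde
Product: 17 (4S)-4-ethynyl-2,2-dimethyl-1,3-dioxolane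
Conditions: dimethyl (1-diazo-2-oxopropyl)phosphonate, K2CO3, MeOH, 0 °C to rt
Reagents that add atoms: dimethyl (1-diazo-2-oxopropyl)phosphonate, COP(=O)(OC)C(=[N+]=[N-])C(C)=O
Why: Ohira–Bestmann (Seyferth–Gilbert) homologation turns CHO into C≡CH without touching the stereocentre (the descriptor changes from R to S only through the priority rules).

**Step 10**
Reactants: 17 (4S)-4-ethynyl-2,2-dimethyl-1,3-dioxolane
Product: 20 2-[(4S)-2,2-dimethyl-1,3-dioxolan-4-yl]prop-2-enoic acid, via alkenylalane 18 (not isolated), via lithium alanate 19 (not isolated)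
Conditions: NiCl2(dppp) (3 mol %), i-Bu2AlH, THF, 0 to 22 °C; MeLi, −78 °C; CO2, −78 to 0 °C; cold 0.5 M HCl work-up
Reagents that add atoms: carbon dioxide, O=C=O
Why: nickel-catalysed α-selective (Markovnikov) hydroalumination puts aluminium on the internal carbon, and carboxylation of the derived ate complex (Zweifel-type) gives the 2-substituted acrylic acid with the stereocentre untouched.

**Step 11**
Reactants: 20 2-[(4S)-2,2-dimethyl-1,3-dioxolan-4-yl]prop-2-enoic acid; 15 4,10-dimethylidene-(5S)-5-(triethylsilyloxy)-7α-[1-(trifluoromethylsulfonyloxy)ethenyl]-trans-decalin-8α-ol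
Product: 22 8α-O-{2-[(4S)-2,2-dimethyl-1,3-dioxolan-4-yl]prop-2-enoyl} ester of 15, via mixed anhydride 21 (not isolated)
Conditions: 2,4,6-trichlorobenzoyl chloride, Et3N, toluene, rt; then 15, DMAP, rt
Reagents that add atoms: none
Why: Yamaguchi esterification acylates the only free hydroxyl (equatorial C8–OH) with no stereocentre touched.

**Step 12**
Reactants: 22 8α-O-{2-[(4S)-2,2-dimethyl-1,3-dioxolan-4-yl]prop-2-enoyl} ester of 15
Product: 23 8α-{2-[(4S)-2,2-dimethyl-1,3-dioxolan-4-yl]prop-2-enoyloxy}-15-(triethylsilyloxy)-12-norcadina-4,10(14),11(13)-trien-11-yl triflate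
Conditions: Re2O7 (5 mol %), Et2O, rt
Reagents that add atoms: none
Why: rhenium-oxo-catalysed 1,3-transposition of the allylic silyl ether (allyl perrhenate, [3,3] shift) runs to the primary ether with the trisubstituted ring alkene C4=C5, and this erases the temporary C5 stereocentre.

**Step 13**
Reactants: 23 8α-{2-[(4S)-2,2-dimethyl-1,3-dioxolan-4-yl]prop-2-enoyloxy}-15-(triethylsilyloxy)-12-norcadina-4,10(14),11(13)-trien-11-yl triflate
Product: 24 8α-{2-[(4S)-2,2-dimethyl-1,3-dioxolan-4-yl]prop-2-enoyloxy}-15-(triethylsilyloxy)cadina-4,10(14),11(13)-trien-12-oic acid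
Conditions: Pd(OAc)2 (5 mol %), dppf (6 mol %), CO (1 atm), Et3N, DMF–H2O, 50 °C
Reagents that add atoms: carbon monoxide, [C-]#[O+]; water, O
Why: palladium-catalysed hydroxycarbonylation of the enol triflate (oxidative addition to zerovalent palladium, CO insertion, hydrolysis of the acylpalladium) gives the acrylic acid with no stereocentre touched.

**Step 14**
Reactants: 24 8α-{2-[(4S)-2,2-dimethyl-1,3-dioxolan-4-yl]prop-2-enoyloxy}-15-(triethylsilyloxy)cadina-4,10(14),11(13)-trien-12-oic acid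
Product: 25 (1S,6S,7R,8R)-8-[(3S)-3,4-dihydroxy-2-methylidenebutanoyloxy]-15-hydroxycadina-4,10(14),11(13)-trien-12-oic acid (target)
Conditions: AcOH–THF–H2O (3:1:1), 35 °C
Reagents that add atoms: none
Why: mild acid hydrolysis removes the primary silyl ether and the acetonide, and the acidic medium avoids base-induced lactonisation of the 4′-hydroxy ester and leaves the 1,1-disubstituted alkenes alone.

**Compound list**
1 | 3-bromobut-3-en-1-ol | OCCC(Br)=C | starting material
2 | 2-bromo-4-iodobut-1-ene | ICCC(Br)=C | intermediate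
3 | 3-methoxyfuran | COc1ccoc1 | starting material
4 | (3-methoxyfuran-2-yl)lithium | [Li]c1occc1OC | intermediate
5 | 2-(3-bromobut-3-en-1-yl)-3-methoxyfuran | C=C(Br)CCc1occc1OC | intermediate
6 | 2-methylfuran | Cc1ccco1 | starting material
7 | (2Z)-4-oxopent-2-enal | CC(=O)/C=C\C=O | intermediate
8 | (3Z,5S)-8-(3-methoxyfuran-2-yl)-6-methylidene-5-(triethylsilyloxy)oct-3-en-2-one | CC(=O)/C=C\[C@H](O[Si](CC)(CC)CC)C(=C)CCc1occc1OC | intermediate
9 | exo cycloadduct: 7-oxanorbornene (O bridging C1 and C8) fused to ring A; acetyl on C7 and C5–C6 bond syn to the O bridge; C10 methyl enol ether; 4-methylidene; (5S)-OSiEt3 | CC(=O)[C@H]1[C@H]2[C@H](O[Si](CC)(CC)CC)C(=C)CC[C@]2(O3)C(OC)=C[C@H]13 | intermediate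
10 | potassium enolate of 9 (C11–O−, C11=C13) | [K+].[O-]C(=C)[C@H]1[C@H]2[C@H](O[Si](CC)(CC)CC)C(=C)CC[C@]2(O3)C(OC)=C[C@H]13 | intermediate
11 | C11 enol triflate of 9 (enol ether intact) | C=C(OS(=O)(=O)C(F)(F)F)[C@H]1[C@H]2[C@H](O[Si](CC)(CC)CC)C(=C)CC[C@]2(O3)C(OC)=C[C@H]13 | intermediate
12 | 1α,8α-epoxy C10 ketone with the C11 enol triflate | C=C(OS(=O)(=O)C(F)(F)F)[C@H]1[C@H]2[C@H](O[Si](CC)(CC)CC)C(=C)CC[C@]2(O3)C(=O)C[C@H]13 | intermediate
13 | bis(diiodosamarium) C10 enolate / C8 alkoxide | C=C(OS(=O)(=O)C(F)(F)F)[C@H]1[C@H]2[C@H](O[Si](CC)(CC)CC)C(=C)CCC2=C(O[Sm](I)I)C[C@H]1O[Sm](I)I | intermediate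
14 | trans-fused 8α-hydroxy C10 ketone (H1α, H6β) | C=C(OS(=O)(=O)C(F)(F)F)[C@H]1[C@H]2[C@H](O[Si](CC)(CC)CC)C(=C)CC[C@@H]2C(=O)C[C@H]1O | intermediate
15 | trans-fused 4,10-dimethylidene 8α-alcohol | C=C(OS(=O)(=O)C(F)(F)F)[C@H]1[C@H]2[C@H](O[Si](CC)(CC)CC)C(=C)CC[C@@H]2C(=C)C[C@H]1O | intermediate
16 | (4R)-2,2-dimethyl-1,3-dioxolane-4-carbaldehyde | O=C[C@H]1COC(C)(C)O1 | starting material
17 | (4S)-4-ethynyl-2,2-dimethyl-1,3-dioxolane | C#C[C@H]1COC(C)(C)O1 | intermediate
18 | {1-[(4R)-2,2-dimethyl-1,3-dioxolan-4-yl]ethenyl}diisobutylalane | C=C([Al](CC(C)C)CC(C)C)[C@H]1COC(C)(C)O1 | intermediate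
19 | lithium methyl alanate of 18 | [Li+].C=C([Al-](C)(CC(C)C)CC(C)C)[C@H]1COC(C)(C)O1 | intermediate
20 | 2-[(4S)-2,2-dimethyl-1,3-dioxolan-4-yl]prop-2-enoic acid | C=C(C(=O)O)[C@H]1COC(C)(C)O1 | intermediate
21 | mixed anhydride of 20 with 2,4,6-trichlorobenzoic acid | C=C(C(=O)OC(=O)c1c(Cl)cc(Cl)cc1Cl)[C@H]2COC(C)(C)O2 | intermediate
22 | 8α-ester of 15 with 20 | C=C(OS(=O)(=O)C(F)(F)F)[C@H]1[C@H]2[C@H](O[Si](CC)(CC)CC)C(=C)CC[C@@H]2C(=C)C[C@H]1OC(=O)C(=C)[C@H]3COC(C)(C)O3 | intermediate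
23 | transposed ether: C4=C5, 15-OSiEt3, C11 enol triflate, 8α-ester | C=C(OS(=O)(=O)C(F)(F)F)[C@H]1[C@H]2C=C(CO[Si](CC)(CC)CC)CC[C@@H]2C(=C)C[C@H]1OC(=O)C(=C)[C@H]3COC(C)(C)O3 | intermediate
24 | 12-oic acid with 15-OSiEt3 and side-chain acetonide | C=C(C(=O)O)[C@H]1[C@H]2C=C(CO[Si](CC)(CC)CC)CC[C@@H]2C(=C)C[C@H]1OC(=O)C(=C)[C@H]3COC(C)(C)O3 | intermediate
25 | (1S,6S,7R,8R)-8-[(3S)-3,4-dihydroxy-2-methylidenebutanoyloxy]-15-hydroxycadina-4,10(14),11(13)-trien-12-oic acid | C=C(C(=O)O)[C@H]1[C@H]2C=C(CO)CC[C@@H]2C(=C)C[C@H]1OC(=O)C(=C)[C@H](O)CO | target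

**Step count**
Total: 14 steps. Longest linear sequence: 11 steps (1, 2, 4, 5, 6, 7, 8, 11, 12, 13, 14). Steps 3, 9 and 10 are side branches.

**Three steps most likely to fail**

Step 4 (asymmetric coupling). The Z ene-dicarbonyl 7 may be reduced by divalent chromium or isomerise, the alkoxide may close onto the ketone, and the sense and level of induction are unproven. The fallback sets out from 5 and comes back at 8. Bromine–lithium exchange on 5 (t-BuLi, THF, −78 °C) and acylation with N-methoxy-N-methyl-3-(trimethylsilyl)prop-2-ynamide give the ynone F1. CBS reduction with (R)-2-methyl-CBS-oxazaborolidine and BH3·SMe2 (alkynyl as the small group) gives the (3R)-propargylic alcohol F2. Et3SiCl/imidazole gives the silyl ether F3, and K2CO3/MeOH at 0 °C removes the C-silyl group to give the terminal alkyne F4. LiN(SiMe3)2 and then N-methoxy-N-methylacetamide give the (5R)-ynone F5. Semihydrogenation over Pd/CaCO3 poisoned with Pb(OAc)2 and quinoline gives the Z enone 8.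

Step 5 (furan Diels–Alder). Risks are an unfavourable equilibrium, Z to E leakage, or a stepwise ionic path that loses the exo/facial control. The fallback uses a Z-locked cyclic dienophile; it sets out from 5 and comes back at 23.
- The vinyllithium from 5 (t-BuLi) is formylated with DMF to the enal F6.
- Me2Zn/ProPhenol-catalysed addition of methyl propiolate (ligand antipode giving 4S) gives the hydroxy ynoate F7.
- Semihydrogenation (Pd/CaCO3, Pb(OAc)2, quinoline) with spontaneous lactonisation gives the (5R)-butenolide F8.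
- Heating F8 in toluene at 90 °C gives the exo lactone cycloadduct F9. The ring oxygen now sits inside, so C5 is epimeric to the main series; this does not matter because C5 is later erased.
- MeLi (1 equiv, −78 °C) opens the lactone to the hydroxy ketone F10, and Et3SiOTf/2,6-lutidine gives the 5-epimer of 9, F11.
- F11 is taken through the conditions of step 6 (potassium enolate F12, enol triflate F13, bridged ketone F14), step 7 (samarium enolate F15, hydroxy ketone F16), step 8 (diene alcohol F17) and step 11 (ester F18).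
- Under the conditions of step 12, C5 becomes sp2 and the material is 23.

Step 12 (rhenium transposition). The acid-sensitive acetonide and silyl ether may not survive, or ionisation may lead to elimination. The fallback sets out from 22 and comes back at 23. HF·pyridine in THF/pyridine removes the silyl group to give the secondary allylic alcohol F19. CBr4/PPh3 followed by LiBr equilibration gives the rearranged primary allylic bromide F20 with the C4=C5 ring alkene. HCO2Na in DMF gives the allylic formate F21, and KHCO3/MeOH at 0 °C gives the primary allylic alcohol F22. Et3SiCl/imidazole returns 23.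

**Further compounds**
F1 | step 4 | 6-(3-methoxyfuran-2-yl)-4-methylidene-1-(trimethylsilyl)hex-1-yn-3-one | C[Si](C)(C)C#CC(=O)C(=C)CCc1occc1OC
F2 | step 4 | (3R)-6-(3-methoxyfuran-2-yl)-4-methylidene-1-(trimethylsilyl)hex-1-yn-3-ol | C[Si](C)(C)C#C[C@H](O)C(=C)CCc1occc1OC
F3 | step 4 | triethylsilyl ether of F2 | C[Si](C)(C)C#C[C@H](O[Si](CC)(CC)CC)C(=C)CCc1occc1OC
F4 | step 4 | (3R)-6-(3-methoxyfuran-2-yl)-4-methylidene-3-(triethylsilyloxy)hex-1-yne | C#C[C@H](O[Si](CC)(CC)CC)C(=C)CCc1occc1OC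
F5 | step 4 | (5R)-8-(3-methoxyfuran-2-yl)-6-methylidene-5-(triethylsilyloxy)oct-3-yn-2-one | CC(=O)C#C[C@H](O[Si](CC)(CC)CC)C(=C)CCc1occc1OC
F6 | step 5 | 4-(3-methoxyfuran-2-yl)-2-methylidenebutanal | C=C(C=O)CCc1occc1OC
F7 | step 5 | methyl (4S)-4-hydroxy-7-(3-methoxyfuran-2-yl)-5-methylidenehept-2-ynoate | COC(=O)C#C[C@@H](O)C(=C)CCc1occc1OC
F8 | step 5 | (5R)-5-[4-(3-methoxyfuran-2-yl)but-1-en-2-yl]furan-2(5H)-one | O=C1C=C[C@H](C(=C)CCc2occc2OC)O1
F9 | step 5 | exo lactone cycloadduct (C11(=O)–O–C5 lactone, O bridge C1–C8, C10 methyl enol ether) | O=C1[C@H]2[C@H]3[C@@H](O1)C(=C)CC[C@]3(O4)C(OC)=C[C@H]24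
F10 | step 5 | 5-epi hydroxy ketone (7-acetyl, 5-OH) | CC(=O)[C@H]1[C@H]2[C@@H](O)C(=C)CC[C@]2(O3)C(OC)=C[C@H]13
F11 | step 5 | 5-epimer of 9 | CC(=O)[C@H]1[C@H]2[C@@H](O[Si](CC)(CC)CC)C(=C)CC[C@]2(O3)C(OC)=C[C@H]13
F12 | step 5 | 5-epimer of 10 | [K+].[O-]C(=C)[C@H]1[C@H]2[C@@H](O[Si](CC)(CC)CC)C(=C)CC[C@]2(O3)C(OC)=C[C@H]13
F13 | step 5 | 5-epimer of 11 | C=C(OS(=O)(=O)C(F)(F)F)[C@H]1[C@H]2[C@@H](O[Si](CC)(CC)CC)C(=C)CC[C@]2(O3)C(OC)=C[C@H]13
F14 | step 5 | 5-epimer of 12 | C=C(OS(=O)(=O)C(F)(F)F)[C@H]1[C@H]2[C@@H](O[Si](CC)(CC)CC)C(=C)CC[C@]2(O3)C(=O)C[C@H]13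
F15 | step 5 | 5-epimer of 13 | C=C(OS(=O)(=O)C(F)(F)F)[C@H]1[C@H]2[C@@H](O[Si](CC)(CC)CC)C(=C)CCC2=C(O[Sm](I)I)C[C@H]1O[Sm](I)I
F16 | step 5 | 5-epimer of 14 | C=C(OS(=O)(=O)C(F)(F)F)[C@H]1[C@H]2[C@@H](O[Si](CC)(CC)CC)C(=C)CC[C@@H]2C(=O)C[C@H]1O
F17 | step 5 | 5-epimer of 15 | C=C(OS(=O)(=O)C(F)(F)F)[C@H]1[C@H]2[C@@H](O[Si](CC)(CC)CC)C(=C)CC[C@@H]2C(=C)C[C@H]1O
F18 | step 5 | 5-epimer of 22 | C=C(OS(=O)(=O)C(F)(F)F)[C@H]1[C@H]2[C@@H](O[Si](CC)(CC)CC)C(=C)CC[C@@H]2C(=C)C[C@H]1OC(=O)C(=C)[C@H]3COC(C)(C)O3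
F19 | step 12 | desilylated 22 (secondary allylic 5-OH) | C=C(OS(=O)(=O)C(F)(F)F)[C@H]1[C@H]2[C@H](O)C(=C)CC[C@@H]2C(=C)C[C@H]1OC(=O)C(=C)[C@H]3COC(C)(C)O3
F20 | step 12 | primary allylic bromide (15-Br, C4=C5) | C=C(OS(=O)(=O)C(F)(F)F)[C@H]1[C@H]2C=C(CBr)CC[C@@H]2C(=C)C[C@H]1OC(=O)C(=C)[C@H]3COC(C)(C)O3
F21 | step 12 | 15-formate | C=C(OS(=O)(=O)C(F)(F)F)[C@H]1[C@H]2C=C(COC=O)CC[C@@H]2C(=C)C[C@H]1OC(=O)C(=C)[C@H]3COC(C)(C)O3
F22 | step 12 | 15-alcohol (desilyl 23) | C=C(OS(=O)(=O)C(F)(F)F)[C@H]1[C@H]2C=C(CO)CC[C@@H]2C(=C)C[C@H]1OC(=O)C(=C)[C@H]3COC(C)(C)O3
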